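The south-east run held more E than the east run, yet its last ratio of Q to G was lower, 0.0989 against 0.120. Their Q differed by 2 percentage points, with each reading scattering by 1.5 points. By hand, paths that each use E once cancel E from that ratio, and I saw nothing against this. Also by hand, more X feeds paths of equal order alike; the north-west run, charged with 0.75 M of X but also with less E than the other two, ended at 0.101, above the south-east run and below the east run.

| flask | X | E | remark | time |
|---|---|---|---|---|
| east | 0.50 M | 0.35 mM | run made earlier |  |
| south-east | 0.50 M | 0.55 mM | run made earlier |  |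
| north-west | 0.75 M | 0.25 mM | run made earlier |  |
| flask | 0.50 M | 0.25 mM |  | 10 min |

| run | time / min | Q / % | G / % |
|---|---|---|---|
| east | 1.00 | 4 | 25 |
| east | 3.00 | 9 | 71 |
| east | 5.00 | 11 | 90 |
| east | 8.00 | 11 | 92 |
| south-east | 1.00 | 0 | 25 |
| south-east | 3.00 | 8 | 74 |
| south-east | 5.00 | 9 | 91 |
| south-east | 8.00 | 9 | 91 |
| north-west | 0.667 | 0 | 12 |
| north-west | 1.33 | 3 | 22 |
| north-west | 3.00 | 6 | 50 |
| north-west | 8.00 | 9 | 89 |

(scatter of a reading: 1.5 percentage points)

1. ratio of Q to G at 6.0 s
2. ratio of Q to G at 1.0 min
3. ratio of Q to G at 10 min

- given per volume of solution although it is solid: X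
- at the start none of X is in solution

I then worked with the fraction left. Pooled over the last readings, the part of the converted X that stood as Q was 0.0963. This Q share, the selectivity, gives Q as the share times one minus the fraction left. Time remained: parallel paths of equal order from one pool hold one ratio from the start, so I committed to 0.107 at each asked time. The readings up to 1.33 min pooled to 0.0833, lower, but their Q ran from 0% to 4% with a scatter of 1.5 points.

The forecast gave 0.09, 0.1 and 0.11, holding that “Q and G therefore look like parallel products from dissolved X, with a roughly constant ratio”. Its earliest value stood lower than mine.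

The flask gave 0.113, 0.113 and 0.113.

    D ⇌ Z, settled at all times (K = 0.560)
    D + E → E + Q (k = 678 M⁻¹ s⁻¹)
    E + Z → E + G (k = 10700 M⁻¹ s⁻¹)
    X ⇌ D, rate k4*(cs4 - [D]) while solid is left; crystals form when [D] > cs4 (solubility = 0.270 M, k = 0.00842 s⁻¹)

At 1.00 min the flask still held 72.9% as solid X, with 0.271% as D and 0.152% as Z, while E, at 100%, turned these into Q and G. By 5.00 min X stood at 0%, with Q at 10.2% and G at 89.8%. The Q share applied to the fraction left at 1.00 min gives 2.57% of Q, and the flask held 2.72%. In a neighbour flask, the same but with 1.0 × 10⁻⁴ M of E, 0% of the X remained, solid or dissolved, so the share gives 9.63% of Q, and that flask ended with 10.2%.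

Readings and results come from a simulation on assumed constants; the scatter is artificial.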